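**Retrosynthetic overview**

1. The lactone ring is made last, by MnO2 oxidative lactonisation of a 2-methylene-1,4-diol (C6–OH / C12–OH), after diacetylation and global desilylation.
2. The cyclohexane ring is made first, by closing C7–C8 with an intramolecular allylsilane–aldehyde (Hosomi–Sakurai) addition that sets C7 and C8.
3. C6–C7 comes from Felkin–Anh addition of an alkenyllithium (iodide fragment: C7, C11–C13) to the C6 aldehyde.
4. C5–C10 (the quaternary/tertiary pair of the 1,5-diene) comes from a Pd-catalysed branch-selective allyl–allyl cross-coupling of an allyl carbonate (C1, C2, C8–C10, C14) with an allylboronate (C3–C6, C15).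
5. All three fragments come from propargyl alcohol by alkyne carbometalation or borylation.

Conventions: labels C1–C15 are the elemane labels (C1=C2 vinyl on C10; C3H2=C4–C15 side chain on C5; ring C5–C10; C11(=C13)–C12 lactone unit on C7; C14 the CH2OH carbon); TBDPS = tert-butyl(diphenyl)silyl, TES = triethylsilyl, TBS = tert-butyl(dimethyl)silyl, Bpin = 4,4,5,5-tetramethyl-1,3,2-dioxaborolan-2-yl, "-SO" = silyloxy; the ligand in step 13 is used as the enantiomer that proves to give (2S,3R)-23.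

**Route**

Step 1
Reactants: 1 prop-2-yn-1-ol
Product: 2 tert-butyl(diphenyl)(prop-2-yn-1-yloxy)silane
Conditions: TBDPSCl, imidazole, CH2Cl2, 0 °C → rt
Reagents that add atoms: tert-butyl(chloro)diphenylsilane, CC(C)(C)[Si](Cl)(c1ccccc1)c1ccccc1
Why: standard silylation of a primary alcohol (silyl ether protection), giving a group that survives every step up to the final fluoride treatment.

Step 2
Reactants: 2 tert-butyl(diphenyl)(prop-2-yn-1-yloxy)silane
Product: 4 methyl 4-(TBDPSO)but-2-ynoate, via lithium acetylide 3 (not isolated)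
Conditions: n-BuLi, THF, −78 °C; then ClCO2Me, −78 → 0 °C
Reagents that add atoms: methyl chloroformate, COC(=O)Cl
Why: deprotonation of the terminal alkyne and C-acylation of the acetylide gives the ynoate that carries C2, C1, C10 and C14.

Step 3
Reactants: 4 methyl 4-(TBDPSO)but-2-ynoate; 5 (1,3-dioxolan-2-ylmethyl)magnesium bromide
Product: 8 methyl (2Z)-4-(TBDPSO)-3-(1,3-dioxolan-2-ylmethyl)but-2-enoate, via organocopper 6 (not isolated), via alkenylcopper adduct 7 (not isolated)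
Conditions: 5 (1.5 equiv), CuI (1.5 equiv), THF, −40 °C; then 4, −78 °C; then MeOH, −78 °C
Reagents that add atoms: none
Why: syn-carbocupration of the ynoate (organocopper conjugate addition) and protonation at −78 °C with retention put the new C9 group cis to H, so the ester is cis to CH2OTBDPS, the alkene geometry needed at C10 for step 13.

Step 4
Reactants: 8 methyl (2Z)-4-(TBDPSO)-3-(1,3-dioxolan-2-ylmethyl)but-2-enoate
Product: 9 (2Z)-4-(TBDPSO)-3-(1,3-dioxolan-2-ylmethyl)but-2-en-1-ol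
Conditions: i-Bu2AlH (2.2 equiv), CH2Cl2, −78 °C
Reagents that add atoms: none
Why: 1,2-reduction of the enoate by the aluminium hydride gives the allylic alcohol without touching the acetal, the silyl ether or the alkene geometry.

Step 5
Reactants: 9 (2Z)-4-(TBDPSO)-3-(1,3-dioxolan-2-ylmethyl)but-2-en-1-ol
Product: 10 tert-butyl (2Z)-4-(TBDPSO)-3-(1,3-dioxolan-2-ylmethyl)but-2-en-1-yl carbonate
Conditions: Boc2O, DMAP (cat.), CH2Cl2, 0 °C → rt
Reagents that add atoms: di-tert-butyl dicarbonate, CC(C)(C)OC(=O)OC(=O)OC(C)(C)C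
Why: O-acylation to the allylic carbonate, which ionises readily with palladium and releases tert-butoxide to activate the boronate partner.

Step 6
Reactants: 1 prop-2-yn-1-ol
Product: 11 triethyl(prop-2-yn-1-yloxy)silane
Conditions: TESCl, imidazole, CH2Cl2, 0 °C
Reagents that add atoms: chlorotriethylsilane, CC[Si](Cl)(CC)CC
Why: standard silylation, chosen so that this acid-labile ether (the future C15 oxygen) falls off together with the acetal in step 16.

Step 7
Reactants: 11 triethyl(prop-2-yn-1-yloxy)silane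
Product: 13 methyl 4-(TESO)but-2-ynoate, via lithium acetylide 12 (not isolated)
Conditions: n-BuLi, THF, −78 °C; then ClCO2Me, −78 → 0 °C
Reagents that add atoms: methyl chloroformate, COC(=O)Cl
Why: acetylide acylation gives the ynoate that carries C6, C5, C4 and C15.

Step 8
Reactants: 13 methyl 4-(TESO)but-2-ynoate
Product: 14 methyl (2Z)-3-(Bpin)-4-(TESO)but-2-enoate
Conditions: B2pin2 (1.1 equiv), CuCl (5 mol %), Xantphos (5 mol %), NaOtBu (10 mol %), MeOH (2 equiv), THF, rt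
Reagents that add atoms: bis(pinacolato)diboron, CC1(C)OB(OC1(C)C)B1OC(C)(C)C(C)(C)O1
Why: copper-catalysed conjugate borylation (syn-borylcupration with boron at the β-carbon, then protonation with retention) gives boron cis to H and the ester cis to CH2OTES.

Step 9
Reactants: 14 methyl (2Z)-3-(Bpin)-4-(TESO)but-2-enoate
Product: 16 methyl (2Z)-3-[(Bpin)methyl]-4-(TESO)but-2-enoate, via boronate complex 15 (not isolated)
Conditions: ICH2Cl (1.5 equiv), n-BuLi (1.4 equiv, slow addition), THF, −100 °C → rt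
Reagents that add atoms: chloroiodomethane, ClCI
Why: Matteson homologation, in which LiCH2Cl made in situ adds to boron and the alkenyl group migrates with loss of chloride and retention of the alkene geometry, giving the allylboronate.

Step 10
Reactants: 16 methyl (2Z)-3-[(Bpin)methyl]-4-(TESO)but-2-enoate
Product: 17 (2Z)-3-[(Bpin)methyl]-4-(TESO)but-2-en-1-ol
Conditions: i-Bu2AlH (2.2 equiv), CH2Cl2, −78 °C
Reagents that add atoms: none
Why: 1,2-reduction of the enoate at low temperature, which the pinacol boronate tolerates, gives the C6 carbinol trans to the CH2Bpin group so that it cannot cyclise onto boron.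

Step 11
Reactants: 1 prop-2-yn-1-ol; 18 [(trimethylsilyl)methyl]magnesium chloride
Product: 21 (2E)-3-iodo-2-[(trimethylsilyl)methyl]prop-2-en-1-ol, via chloromagnesium alkoxide 19 (not isolated), via oxamagnesacycle 20 (not isolated)
Conditions: 18 (2.5 equiv), CuI (10 mol %), Et2O, 0 °C → rt; then I2, THF, −78 → 0 °C
Reagents that add atoms: iodine, [I][I]
Why: copper-catalysed anti-carbomagnesiation of the propargylic alkoxide (chelate-controlled) gives a cyclic alkenylmagnesium that is iodinated with retention, so iodine is cis to CH2OH and the allylsilane CH2 is trans.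

Step 12
Reactants: 21 (2E)-3-iodo-2-[(trimethylsilyl)methyl]prop-2-en-1-ol
Product: 22 tert-butyl({(2E)-3-iodo-2-[(trimethylsilyl)methyl]prop-2-en-1-yl}oxy)diphenylsilane
Conditions: TBDPSCl, imidazole, CH2Cl2, rt
Reagents that add atoms: tert-butyl(chloro)diphenylsilane, CC(C)(C)[Si](Cl)(c1ccccc1)c1ccccc1
Why: standard silylation with a bulky group that also suppresses 1,4 oxygen-to-carbon silyl migration in the derived alkenyllithium.

Step 13
Reactants: 10 tert-butyl (2Z)-4-(TBDPSO)-3-(1,3-dioxolan-2-ylmethyl)but-2-en-1-yl carbonate; 17 (2Z)-3-[(Bpin)methyl]-4-(TESO)but-2-en-1-ol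
Product: 23 (2S,3R)-3-[(TBDPSO)methyl]-3-(1,3-dioxolan-2-ylmethyl)-2-[3-(TESO)prop-1-en-2-yl]pent-4-en-1-ol
Conditions: Pd2(dba)3 (2.5 mol %), MeO-furyl-BIPHEP (6 mol %) of the enantiomeric series that gives (2S,3R)-23, THF, 60 °C
Reagents that add atoms: none
Why: Proposed new method: zerovalent palladium ionises carbonate 10, the released tert-butoxide activates boronate 17 for transmetalation, and the small-bite-angle diphosphine holds a bis(η1-allyl)palladium that undergoes chair-like 3,3'-reductive elimination joining the two more substituted termini (C10–C5), with C9 and C6 pseudo-equatorial because of the (Z) geometry of both partners (this fixes the C5/C10 relative configuration) and the ligand fixing the absolute sense; the closest known reaction type is the Pd-catalysed branch-selective enantioselective allyl–allyl cross-coupling of allylboronates with allylic electrophiles, which has not been shown for a γ,γ-disubstituted electrophile paired with a 2,3-disubstituted, oxygen-functionalised allylboronate carrying a free hydroxyl group.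

Step 14
Reactants: 23 (2S,3R)-3-[(TBDPSO)methyl]-3-(1,3-dioxolan-2-ylmethyl)-2-[3-(TESO)prop-1-en-2-yl]pent-4-en-1-ol
Product: 24 (2S,3R)-3-[(TBDPSO)methyl]-3-(1,3-dioxolan-2-ylmethyl)-2-[3-(TESO)prop-1-en-2-yl]pent-4-enal
Conditions: Dess–Martin periodinane, pyridine, CH2Cl2, 0 °C; used crude
Reagents that add atoms: none
Why: buffered Dess–Martin oxidation of the primary alcohol is mild enough to keep the C5 stereocentre and the β,γ-alkene of the aldehyde in place.

Step 15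
Reactants: 22 tert-butyl({(2E)-3-iodo-2-[(trimethylsilyl)methyl]prop-2-en-1-yl}oxy)diphenylsilane; 24 (2S,3R)-3-[(TBDPSO)methyl]-3-(1,3-dioxolan-2-ylmethyl)-2-[3-(TESO)prop-1-en-2-yl]pent-4-enal
Product: 27 (3R,4S,5S,6E)-5-(TBSO)-3,7-bis[(TBDPSO)methyl]-3-(1,3-dioxolan-2-ylmethyl)-4-[3-(TESO)prop-1-en-2-yl]-8-(trimethylsilyl)octa-1,6-diene, via alkenyllithium 25 (not isolated), via lithium alkoxide 26 (not isolated)
Conditions: 22 (1.3 equiv), t-BuLi (2.6 equiv), Et2O, −78 °C; then 24, −78 °C; then TBSOTf (1.4 equiv), −78 → 0 °C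
Reagents that add atoms: tert-butyldimethylsilyl trifluoromethanesulfonate, CC(C)(C)[Si](C)(C)OS(=O)(=O)C(F)(F)F
Why: iodine–lithium exchange with retention gives the alkenyllithium, which adds to the α-branched aldehyde in the Felkin–Anh sense (quaternary C10 as the large group anti to the nucleophile) to set C6, and the lithium alkoxide is silylated in the same flask.

Step 16
Reactants: 27 (3R,4S,5S,6E)-5-(TBSO)-3,7-bis[(TBDPSO)methyl]-3-(1,3-dioxolan-2-ylmethyl)-4-[3-(TESO)prop-1-en-2-yl]-8-(trimethylsilyl)octa-1,6-diene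
Product: 28 (3R,4S,5S,6E)-5-(TBSO)-3,7-bis[(TBDPSO)methyl]-3-ethenyl-4-(3-hydroxyprop-1-en-2-yl)-8-(trimethylsilyl)oct-6-enal
Conditions: PPTS (0.2 equiv), acetone/H2O (10:1), 50 °C
Reagents that add atoms: water, O
Why: acid-catalysed acetal hydrolysis frees the C8 aldehyde and the same weak acid cleaves the primary TES ether, while the hindered secondary TBS ether, the TBDPS ethers and the allylsilane are stable.

Step 17
Reactants: 28 (3R,4S,5S,6E)-5-(TBSO)-3,7-bis[(TBDPSO)methyl]-3-ethenyl-4-(3-hydroxyprop-1-en-2-yl)-8-(trimethylsilyl)oct-6-enal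
Product: 29 (1S,2R,3R,4S,5R)-3-(TBSO)-2-[3-(TBDPSO)prop-1-en-2-yl]-5-[(TBDPSO)methyl]-5-ethenyl-4-(3-hydroxyprop-1-en-2-yl)cyclohexan-1-ol
Conditions: BF3·OEt2 (2.5 equiv), CH2Cl2, −78 °C; then aq. NaHCO3
Reagents that add atoms: none
Why: intramolecular Hosomi–Sakurai allylation, in which C7 of the 2-substituted allylsilane (far more nucleophilic than the other alkenes) attacks the BF3-activated C8 aldehyde through a chair where A(1,3) strain (C6–H eclipsing the alkene beside the cis CH2OTBDPS) puts the tether on the face anti to C6–OTBS and the complexed oxygen stays equatorial to avoid the axial CH2OTBDPS on C10, so C7 forms trans to C8 and to C6–O.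

Step 18
Reactants: 29 (1S,2R,3R,4S,5R)-3-(TBSO)-2-[3-(TBDPSO)prop-1-en-2-yl]-5-[(TBDPSO)methyl]-5-ethenyl-4-(3-hydroxyprop-1-en-2-yl)cyclohexan-1-ol
Product: 30 (1S,2R,3R,4S,5R)-4-[3-(acetyloxy)prop-1-en-2-yl]-3-(TBSO)-2-[3-(TBDPSO)prop-1-en-2-yl]-5-[(TBDPSO)methyl]-5-ethenylcyclohexyl acetate
Conditions: Ac2O, pyridine, DMAP (cat.), CH2Cl2, rt
Reagents that add atoms: acetic anhydride, CC(=O)OC(C)=O
Why: acetylation of the only two free hydroxyls (C8 and C15) installs both acetates of the target in one operation.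

Step 19
Reactants: 30 (1S,2R,3R,4S,5R)-4-[3-(acetyloxy)prop-1-en-2-yl]-3-(TBSO)-2-[3-(TBDPSO)prop-1-en-2-yl]-5-[(TBDPSO)methyl]-5-ethenylcyclohexyl acetate
Product: 31 (1S,2S,3R,4S,5R)-4-[3-(acetyloxy)prop-1-en-2-yl]-5-ethenyl-3-hydroxy-5-(hydroxymethyl)-2-(3-hydroxyprop-1-en-2-yl)cyclohexyl acetate
Conditions: HF·pyridine (excess), pyridine/THF, 0 °C → rt, 48 h
Reagents that add atoms: none
Why: fluoride desilylation under buffered, weakly acidic conditions removes all three silyl ethers without cleaving or migrating the acetates.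

Step 20
Reactants: 31 (1S,2S,3R,4S,5R)-4-[3-(acetyloxy)prop-1-en-2-yl]-5-ethenyl-3-hydroxy-5-(hydroxymethyl)-2-(3-hydroxyprop-1-en-2-yl)cyclohexyl acetate
Product: 34 (3aR,4S,6R,7S,7aR)-7-[3-(acetyloxy)prop-1-en-2-yl]-6-ethenyl-6-(hydroxymethyl)-3-methylidene-2-oxooctahydro-1-benzofuran-4-yl acetate, via hydroxy enal 32 (not isolated), via lactol 33 (not isolated)
Conditions: MnO2 (activated, 30 equiv), CH2Cl2, rt
Reagents that add atoms: none
Why: MnO2 oxidises only the allylic primary alcohol (C12) to the enal, which closes with the C6 hydroxyl to a lactol that is oxidised on to the α-methylene lactone (oxidative lactonisation of a 2-methylene-1,4-diol), leaving the neopentyl C14 alcohol, the acetates and all stereocentres untouched.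

**Compound list**

1 | prop-2-yn-1-ol | C#CCO | starting material
2 | tert-butyl(diphenyl)(prop-2-yn-1-yloxy)silane | C#CCO[Si](c1ccccc1)(c1ccccc1)C(C)(C)C | intermediate
3 | (3-TBDPSO-prop-1-yn-1-yl)lithium (not isolated) | [Li]C#CCO[Si](c1ccccc1)(c1ccccc1)C(C)(C)C | intermediate
4 | methyl 4-(TBDPSO)but-2-ynoate | COC(=O)C#CCO[Si](c1ccccc1)(c1ccccc1)C(C)(C)C | intermediate
5 | (1,3-dioxolan-2-ylmethyl)magnesium bromide | Br[Mg]CC1OCCO1 | starting material
6 | (1,3-dioxolan-2-ylmethyl)copper (not isolated) | [Cu]CC1OCCO1 | intermediate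
7 | methyl (2E)-4-(TBDPSO)-2-cuprio-3-(1,3-dioxolan-2-ylmethyl)but-2-enoate, Cu cis to the dioxolanylmethyl group (not isolated) | COC(=O)/C([Cu])=C(\CO[Si](c1ccccc1)(c1ccccc1)C(C)(C)C)CC1OCCO1 | intermediate
8 | methyl (2Z)-4-(TBDPSO)-3-(1,3-dioxolan-2-ylmethyl)but-2-enoate | COC(=O)/C=C(\CO[Si](c1ccccc1)(c1ccccc1)C(C)(C)C)CC1OCCO1 | intermediate
9 | (2Z)-4-(TBDPSO)-3-(1,3-dioxolan-2-ylmethyl)but-2-en-1-ol | OC/C=C(\CO[Si](c1ccccc1)(c1ccccc1)C(C)(C)C)CC1OCCO1 | intermediate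
10 | tert-butyl (2Z)-4-(TBDPSO)-3-(1,3-dioxolan-2-ylmethyl)but-2-en-1-yl carbonate | CC(C)(C)OC(=O)OC/C=C(\CO[Si](c1ccccc1)(c1ccccc1)C(C)(C)C)CC1OCCO1 | intermediate
11 | triethyl(prop-2-yn-1-yloxy)silane | C#CCO[Si](CC)(CC)CC | intermediate
12 | (3-TESO-prop-1-yn-1-yl)lithium (not isolated) | [Li]C#CCO[Si](CC)(CC)CC | intermediate
13 | methyl 4-(TESO)but-2-ynoate | COC(=O)C#CCO[Si](CC)(CC)CC | intermediate
14 | methyl (2Z)-3-(Bpin)-4-(TESO)but-2-enoate | COC(=O)/C=C(\CO[Si](CC)(CC)CC)B1OC(C)(C)C(C)(C)O1 | intermediate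
15 | lithium (chloromethyl)boronate complex of 14 (not isolated) | COC(=O)/C=C(\CO[Si](CC)(CC)CC)[B-]1(CCl)OC(C)(C)C(C)(C)O1.[Li+] | intermediate
16 | methyl (2Z)-3-[(Bpin)methyl]-4-(TESO)but-2-enoate | COC(=O)/C=C(\CO[Si](CC)(CC)CC)CB1OC(C)(C)C(C)(C)O1 | intermediate
17 | (2Z)-3-[(Bpin)methyl]-4-(TESO)but-2-en-1-ol | OC/C=C(\CO[Si](CC)(CC)CC)CB1OC(C)(C)C(C)(C)O1 | intermediate
18 | [(trimethylsilyl)methyl]magnesium chloride | C[Si](C)(C)C[Mg]Cl | starting material
19 | chloromagnesium prop-2-yn-1-olate (not isolated) | C#CCO[Mg]Cl | intermediate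
20 | 4-[(trimethylsilyl)methyl]-2,5-dihydro-1,2-oxamagnesole, cyclic alkenylmagnesium alkoxide (not isolated) | C[Si](C)(C)CC1=C[Mg]OC1 | intermediate
21 | (2E)-3-iodo-2-[(trimethylsilyl)methyl]prop-2-en-1-ol (iodine cis to CH2OH) | I/C=C(\CO)C[Si](C)(C)C | intermediate
22 | tert-butyl({(2E)-3-iodo-2-[(trimethylsilyl)methyl]prop-2-en-1-yl}oxy)diphenylsilane | I/C=C(\CO[Si](c1ccccc1)(c1ccccc1)C(C)(C)C)C[Si](C)(C)C | intermediate
23 | (2S,3R)-3-[(TBDPSO)methyl]-3-(1,3-dioxolan-2-ylmethyl)-2-[3-(TESO)prop-1-en-2-yl]pent-4-en-1-ol | C=C[C@](CO[Si](c1ccccc1)(c1ccccc1)C(C)(C)C)(CC1OCCO1)[C@@H](CO)C(=C)CO[Si](CC)(CC)CC | intermediate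
24 | (2S,3R)-3-[(TBDPSO)methyl]-3-(1,3-dioxolan-2-ylmethyl)-2-[3-(TESO)prop-1-en-2-yl]pent-4-enal | C=C[C@](CO[Si](c1ccccc1)(c1ccccc1)C(C)(C)C)(CC1OCCO1)[C@@H](C=O)C(=C)CO[Si](CC)(CC)CC | intermediate
25 | {(1E)-3-(TBDPSO)-2-[(trimethylsilyl)methyl]prop-1-en-1-yl}lithium, Li cis to CH2OTBDPS (not isolated) | [Li]/C=C(\CO[Si](c1ccccc1)(c1ccccc1)C(C)(C)C)C[Si](C)(C)C | intermediate
26 | lithium (3R,4S,5S,6E)-3,7-bis[(TBDPSO)methyl]-3-(1,3-dioxolan-2-ylmethyl)-4-[3-(TESO)prop-1-en-2-yl]-8-(trimethylsilyl)octa-1,6-dien-5-olate (not isolated) | C=C[C@](CO[Si](c1ccccc1)(c1ccccc1)C(C)(C)C)(CC1OCCO1)[C@@H]([C@@H](O[Li])/C=C(\CO[Si](c1ccccc1)(c1ccccc1)C(C)(C)C)C[Si](C)(C)C)C(=C)CO[Si](CC)(CC)CC | intermediate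
27 | (3R,4S,5S,6E)-5-(TBSO)-3,7-bis[(TBDPSO)methyl]-3-(1,3-dioxolan-2-ylmethyl)-4-[3-(TESO)prop-1-en-2-yl]-8-(trimethylsilyl)octa-1,6-diene | C=C[C@](CO[Si](c1ccccc1)(c1ccccc1)C(C)(C)C)(CC1OCCO1)[C@@H]([C@@H](O[Si](C)(C)C(C)(C)C)/C=C(\CO[Si](c1ccccc1)(c1ccccc1)C(C)(C)C)C[Si](C)(C)C)C(=C)CO[Si](CC)(CC)CC | intermediate
28 | (3R,4S,5S,6E)-5-(TBSO)-3,7-bis[(TBDPSO)methyl]-3-ethenyl-4-(3-hydroxyprop-1-en-2-yl)-8-(trimethylsilyl)oct-6-enal | C=C[C@](CO[Si](c1ccccc1)(c1ccccc1)C(C)(C)C)(CC=O)[C@@H]([C@@H](O[Si](C)(C)C(C)(C)C)/C=C(\CO[Si](c1ccccc1)(c1ccccc1)C(C)(C)C)C[Si](C)(C)C)C(=C)CO | intermediate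
29 | (1S,2R,3R,4S,5R)-3-(TBSO)-2-[3-(TBDPSO)prop-1-en-2-yl]-5-[(TBDPSO)methyl]-5-ethenyl-4-(3-hydroxyprop-1-en-2-yl)cyclohexan-1-ol (vinyl cis to both ring oxygens; the C5 and C7 side chains and CH2O on C10 on the other face) | C=C[C@]1(CO[Si](c2ccccc2)(c2ccccc2)C(C)(C)C)C[C@H](O)[C@@H](C(=C)CO[Si](c2ccccc2)(c2ccccc2)C(C)(C)C)[C@H](O[Si](C)(C)C(C)(C)C)[C@H]1C(=C)CO | intermediate
30 | (1S,2R,3R,4S,5R)-4-[3-(acetyloxy)prop-1-en-2-yl]-3-(TBSO)-2-[3-(TBDPSO)prop-1-en-2-yl]-5-[(TBDPSO)methyl]-5-ethenylcyclohexyl acetate | C=C[C@]1(CO[Si](c2ccccc2)(c2ccccc2)C(C)(C)C)C[C@H](OC(C)=O)[C@@H](C(=C)CO[Si](c2ccccc2)(c2ccccc2)C(C)(C)C)[C@H](O[Si](C)(C)C(C)(C)C)[C@H]1C(=C)COC(C)=O | intermediate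
31 | (1S,2S,3R,4S,5R)-4-[3-(acetyloxy)prop-1-en-2-yl]-5-ethenyl-3-hydroxy-5-(hydroxymethyl)-2-(3-hydroxyprop-1-en-2-yl)cyclohexyl acetate | C=C[C@]1(CO)C[C@H](OC(C)=O)[C@@H](C(=C)CO)[C@H](O)[C@H]1C(=C)COC(C)=O | intermediate
32 | (1S,2S,3R,4S,5R)-4-[3-(acetyloxy)prop-1-en-2-yl]-5-ethenyl-3-hydroxy-5-(hydroxymethyl)-2-(3-oxoprop-1-en-2-yl)cyclohexyl acetate (not isolated) | C=C[C@]1(CO)C[C@H](OC(C)=O)[C@@H](C(=C)C=O)[C@H](O)[C@H]1C(=C)COC(C)=O | intermediate
33 | (3aR,4S,6R,7S,7aR)-7-[3-(acetyloxy)prop-1-en-2-yl]-6-ethenyl-2-hydroxy-6-(hydroxymethyl)-3-methylideneoctahydro-1-benzofuran-4-yl acetate, both C2 epimers (not isolated) | C=C[C@]1(CO)C[C@H](OC(C)=O)[C@H]2C(=C)C(O)O[C@@H]2[C@H]1C(=C)COC(C)=O | intermediate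
34 | (3aR,4S,6R,7S,7aR)-7-[3-(acetyloxy)prop-1-en-2-yl]-6-ethenyl-6-(hydroxymethyl)-3-methylidene-2-oxooctahydro-1-benzofuran-4-yl acetate (CNP0240658.1) | C=C[C@]1(CO)C[C@H](OC(C)=O)[C@H]2C(=C)C(=O)O[C@@H]2[C@H]1C(=C)COC(C)=O | target

**Step count and risks**

Total step count: 20. Longest linear sequence: 13 (steps 1–5 or 6–10, then 13–20).

Three steps most likely to fail:

Step 13 (the new coupling). Branch/branch regioselectivity and diastereocontrol at a congested quaternary–tertiary bond are unproven, and the stereochemical argument rests on a chair-like reductive elimination. Fallback with known chemistry, setting out from 9 and 16 and coming back at 23: 16 is protodeborylated with allyl transposition (CsF, MeOH, 0 °C) to methyl 3-[(TESO)methyl]but-3-enoate F1, hydrolysed (Me3SnOH, 1,2-dichloroethane, 70 °C) to 3-[(TESO)methyl]but-3-enoic acid F2, and esterified with 9 (DCC, DMAP) to (2Z)-4-(TBDPSO)-3-(1,3-dioxolan-2-ylmethyl)but-2-en-1-yl 3-[(TESO)methyl]but-3-enoate F3. An enantioselective ester-enolate Claisen rearrangement mediated by a chiral C2-symmetric bromodiazaborolidine (Et3N, toluene/hexane, −78 °C → rt; chair transition state with the E(O)-boron enolate and the (Z)-allyl unit) gives (2S,3R)-3-[(TBDPSO)methyl]-3-(1,3-dioxolan-2-ylmethyl)-2-[3-(TESO)prop-1-en-2-yl]pent-4-enoic acid F4, and LiAlH4 reduction returns 23.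

Step 15. The basic alkenyllithium may enolise the hindered, doubly activated aldehyde, Felkin selectivity may be moderate, and the one-pot silylation must outrun acetal activation. Fallback, setting out from 22 and 24 and coming back at 27: a non-basic Ni/Cr-mediated (Nozaki–Hiyama–Kishi) alkenylation under reagent control (CrCl2, NiCl2 cat., chiral sulfonamide ligand, Et3N, MeCN/THF, rt) gives the free carbinol (3R,4S,5S,6E)-3,7-bis[(TBDPSO)methyl]-3-(1,3-dioxolan-2-ylmethyl)-4-[3-(TESO)prop-1-en-2-yl]-8-(trimethylsilyl)octa-1,6-dien-5-ol F5, which is silylated in a separate operation (TBSOTf, 2,6-lutidine, CH2Cl2, −78 °C) to 27.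

Step 17. The open transition state may give some C8 epimer, and protodesilylation or ionisation of the allylic silyl ether can compete. Fallback, setting out from 24 (with 1 as the source of the new iodide) and coming back at 29, replaces the allylsilane addition by a silicon-free carbonyl-ene closure: 1 is converted (MeMgBr, CuI; then I2) into (2Z)-3-iodo-2-methylprop-2-en-1-ol F6 and silylated to tert-butyl{[(2Z)-3-iodo-2-methylprop-2-en-1-yl]oxy}diphenylsilane F7. F7 is taken with 24 through the operations of steps 15 and 16 to give (3R,4S,5S,6Z)-5-(TBSO)-3,7-bis[(TBDPSO)methyl]-3-(1,3-dioxolan-2-ylmethyl)-4-[3-(TESO)prop-1-en-2-yl]octa-1,6-diene F8 and then (3R,4S,5S,6Z)-5-(TBSO)-3,7-bis[(TBDPSO)methyl]-3-ethenyl-4-(3-hydroxyprop-1-en-2-yl)oct-6-enal F9. Me2AlCl (3 equiv, CH2Cl2, −78 → −20 °C) then effects a type 1 carbonyl-ene cyclisation through the same chair, the hydrogen coming from the methyl group syn to H7 and the aluminium alkoxide at C15 deactivating the other 1,1-disubstituted alkene, which gives 29 directly.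

**Further compounds**

F1 | step 13 | methyl 3-[(TESO)methyl]but-3-enoate | C=C(CO[Si](CC)(CC)CC)CC(=O)OC
F2 | step 13 | 3-[(TESO)methyl]but-3-enoic acid | C=C(CO[Si](CC)(CC)CC)CC(=O)O
F3 | step 13 | (2Z)-4-(TBDPSO)-3-(1,3-dioxolan-2-ylmethyl)but-2-en-1-yl 3-[(TESO)methyl]but-3-enoate | C=C(CO[Si](CC)(CC)CC)CC(=O)OC/C=C(\CO[Si](c1ccccc1)(c1ccccc1)C(C)(C)C)CC1OCCO1
F4 | step 13 | (2S,3R)-3-[(TBDPSO)methyl]-3-(1,3-dioxolan-2-ylmethyl)-2-[3-(TESO)prop-1-en-2-yl]pent-4-enoic acid | C=C[C@](CO[Si](c1ccccc1)(c1ccccc1)C(C)(C)C)(CC1OCCO1)[C@@H](C(=O)O)C(=C)CO[Si](CC)(CC)CC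
F5 | step 15 | (3R,4S,5S,6E)-3,7-bis[(TBDPSO)methyl]-3-(1,3-dioxolan-2-ylmethyl)-4-[3-(TESO)prop-1-en-2-yl]-8-(trimethylsilyl)octa-1,6-dien-5-ol | C=C[C@](CO[Si](c1ccccc1)(c1ccccc1)C(C)(C)C)(CC1OCCO1)[C@@H]([C@@H](O)/C=C(\CO[Si](c1ccccc1)(c1ccccc1)C(C)(C)C)C[Si](C)(C)C)C(=C)CO[Si](CC)(CC)CC
F6 | step 17 | (2Z)-3-iodo-2-methylprop-2-en-1-ol | I/C=C(\CO)C
F7 | step 17 | tert-butyl{[(2Z)-3-iodo-2-methylprop-2-en-1-yl]oxy}diphenylsilane | I/C=C(\CO[Si](c1ccccc1)(c1ccccc1)C(C)(C)C)C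
F8 | step 17 | (3R,4S,5S,6Z)-5-(TBSO)-3,7-bis[(TBDPSO)methyl]-3-(1,3-dioxolan-2-ylmethyl)-4-[3-(TESO)prop-1-en-2-yl]octa-1,6-diene | C=C[C@](CO[Si](c1ccccc1)(c1ccccc1)C(C)(C)C)(CC1OCCO1)[C@@H]([C@@H](O[Si](C)(C)C(C)(C)C)/C=C(\CO[Si](c1ccccc1)(c1ccccc1)C(C)(C)C)C)C(=C)CO[Si](CC)(CC)CC
F9 | step 17 | (3R,4S,5S,6Z)-5-(TBSO)-3,7-bis[(TBDPSO)methyl]-3-ethenyl-4-(3-hydroxyprop-1-en-2-yl)oct-6-enal | C=C[C@](CO[Si](c1ccccc1)(c1ccccc1)C(C)(C)C)(CC=O)[C@@H]([C@@H](O[Si](C)(C)C(C)(C)C)/C=C(\CO[Si](c1ccccc1)(c1ccccc1)C(C)(C)C)C)C(=C)CO
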